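**Retrosynthetic overview**

- The target comes from a ten-membered 8-hydroxy α-methylene lactone by methacryloylation, epoxidation of the 1(10)-alkene and desilylation of O15.
- Key disconnection C7–C8: a samarium ketyl at C8 (from the aldehyde) adds to C7 of a 3-(phenylsulfonylmethyl)butenolide; loss of sulfinate gives the exocyclic methylene. This closes the carbocycle and sets C7 and C8.
- The seco-aldehyde comes from a C3–C4 asymmetric Ni/Cr coupling of a (Z)-iodoalkenyl butenolide with (E)-4-methyl-6-silyloxyhex-3-enal (but-3-yn-1-ol, carboalumination, ethylene oxide).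
- The iodoalkenyl butenolide comes from ring-closing metathesis of an acrylate ester, made by directed trans-hydroalumination/iodination of the alkynylation product of cinnamaldehyde and a propargyl silyl ether (sets C6 and the 4Z geometry).
- Ring order: butenolide (metathesis), then the ten-membered carbocycle (which turns the butenolide into the α-methylene-γ-lactone), then the epoxide last.

Atom labels C1–C15 are the germacrane numbers of the target (C12 lactone carbonyl, C13 exocyclic methylene, C14 methyl on C10, C15 hydroxymethyl on C4).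

Assumption: the chiral ligands of steps 5 and 9 are specified by the aldehyde face they must deliver (Re in both); the ligand enantiomer that gives this sense is the one used.

**Route**

Step 1
Reactants: 1 2-(bromomethyl)prop-2-enoic acid; 2 sodium benzenesulfinate
Product: 3 2-[(phenylsulfonyl)methyl]prop-2-enoic acid
Conditions: MeOH, reflux
Reagents that add atoms: none
Why: Sulfinate S-alkylation of an activated allylic bromide (SN2/SN2′, both paths give the same allyl sulfone) is the standard preparation of 2-(sulfonylmethyl)acrylates; no stereocenter is formed.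

Step 2
Reactants: 4 but-3-yn-1-ol
Product: 5 (but-3-yn-1-yloxy)triethylsilane
Conditions: TESCl, imidazole, CH2Cl2, 0 °C to rt
Reagents that add atoms: chlorotriethylsilane, CC[Si](Cl)(CC)CC
Why: Routine silyl ether formation masks the future C8 oxygen as a primary TES ether that is later oxidised directly to the aldehyde; no stereocenter.

Step 3
Reactants: 5 (but-3-yn-1-yloxy)triethylsilane
Product: 8 (E)-4-methyl-6-[(triethylsilyl)oxy]hex-3-en-1-ol, via alkenyldimethylalane 6 (not isolated), via lithium alkenylalanate 7 (not isolated)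
Conditions: Me3Al, Cp2ZrCl2 (20 mol %), CH2Cl2, 0 °C to rt; then n-BuLi, THF, −78 °C; then ethylene oxide, −78 to 0 °C
Reagents that add atoms: trimethylaluminium, C[Al](C)C; ethylene oxide, C1CO1
Why: Negishi zirconium-catalysed carboalumination adds methyl and aluminium syn across the terminal alkyne (this fixes the 1(10)E trisubstituted alkene), and the derived lithium alanate opens ethylene oxide with retention of alkene geometry to add C2 and C3.

Step 4
Reactants: 8 (E)-4-methyl-6-[(triethylsilyl)oxy]hex-3-en-1-ol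
Product: 9 (E)-4-methyl-6-[(triethylsilyl)oxy]hex-3-enal
Conditions: Dess–Martin periodinane, pyridine, CH2Cl2, 0 °C (used crude)
Reagents that add atoms: none
Why: Pyridine-buffered Dess–Martin oxidation gives the β,γ-unsaturated aldehyde without moving the double bond into conjugation.

Step 5
Reactants: 10 (E)-cinnamaldehyde; 11 tert-butyldimethyl(prop-2-yn-1-yloxy)silane
Product: 13 (1E,3S)-6-[(tert-butyldimethylsilyl)oxy]-1-phenylhex-1-en-4-yn-3-ol, via methylzinc alkynide 12 (not isolated)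
Conditions: Me2Zn, ProPhenol ligand (2,6-bis{[2-(hydroxydiphenylmethyl)pyrrolidin-1-yl]methyl}-4-methylphenol, Re-face-selective enantiomer, 10 mol %), Ph3PO (20 mol %), toluene, 0 °C
Reagents that add atoms: none
Why: Trost dinuclear-zinc ProPhenol asymmetric alkynylation, for which enals are the best substrates, delivers the alkynyl group to the Re face of the aldehyde and so sets the future C6 stereocenter (S here, R in the target after the priority change).

Step 6
Reactants: 13 (1E,3S)-6-[(tert-butyldimethylsilyl)oxy]-1-phenylhex-1-en-4-yn-3-ol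
Product: 15 (1E,3S,4Z)-6-[(tert-butyldimethylsilyl)oxy]-5-iodo-1-phenylhexa-1,4-dien-3-ol, via cyclic sodium alkenylalanate 14 (not isolated)
Conditions: NaAlH2(OCH2CH2OMe)2, THF, 0 °C; then I2, −78 °C
Reagents that add atoms: iodine, II
Why: Hydroxyl-directed trans-hydroalumination puts hydride on the proximal alkyne carbon (C5) and aluminium on the distal one (C4) within a five-membered alkoxyalanate, and iododealumination with retention gives the Z-iodoalkene that carries the 4Z geometry; the low temperature suppresses β-elimination of the silyloxy group to an allene.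

Step 7
Reactants: 15 (1E,3S,4Z)-6-[(tert-butyldimethylsilyl)oxy]-5-iodo-1-phenylhexa-1,4-dien-3-ol; 3 2-[(phenylsulfonyl)methyl]prop-2-enoic acid
Product: 16 (1E,3S,4Z)-6-[(tert-butyldimethylsilyl)oxy]-5-iodo-1-phenylhexa-1,4-dien-3-yl 2-[(phenylsulfonyl)methyl]prop-2-enoate
Conditions: DIC, DMAP (5 mol %), CH2Cl2, 0 °C
Reagents that add atoms: none
Why: Steglich esterification acylates the secondary alcohol without touching the C6–O bond, so the configuration is retained.

Step 8
Reactants: 16 (1E,3S,4Z)-6-[(tert-butyldimethylsilyl)oxy]-5-iodo-1-phenylhexa-1,4-dien-3-yl 2-[(phenylsulfonyl)methyl]prop-2-enoate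
Product: 17 (S)-5-{(Z)-3-[(tert-butyldimethylsilyl)oxy]-2-iodoprop-1-en-1-yl}-3-[(phenylsulfonyl)methyl]furan-2(5H)-one
Conditions: second-generation Grubbs catalyst (5 mol %), toluene, 80 °C
Reagents that add atoms: none
Why: Ring-closing metathesis forms the five-membered butenolide with loss of styrene, the trisubstituted iodoalkene being inert to the ruthenium carbene; C6 is untouched.

Step 9
Reactants: 17 (S)-5-{(Z)-3-[(tert-butyldimethylsilyl)oxy]-2-iodoprop-1-en-1-yl}-3-[(phenylsulfonyl)methyl]furan-2(5H)-one; 9 (E)-4-methyl-6-[(triethylsilyl)oxy]hex-3-enal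
Product: 18 (R)-5-{(1Z,3S,5E)-2-{[(tert-butyldimethylsilyl)oxy]methyl}-3-hydroxy-6-methyl-8-[(triethylsilyl)oxy]octa-1,5-dien-1-yl}-3-[(phenylsulfonyl)methyl]furan-2(5H)-one
Conditions: CrCl2, NiCl2 (2 mol %), N-[2-(4-isopropyl-4,5-dihydro-1,3-oxazol-2-yl)-6-methylphenyl]methanesulfonamide (Re-face-selective enantiomer), Et3N, THF, rt
Reagents that add atoms: none
Why: Nozaki–Hiyama–Kishi coupling in its ligand-controlled asymmetric form: zerovalent nickel inserts into the C–I bond with retention of the Z geometry, transmetalation to trivalent chromium gives an alkenylchromium that adds only to the aldehyde, and the sulfonamide ligand directs Re-face attack to set 3S; lactone, sulfone and silyl ethers are inert.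

Step 10
Reactants: 18 (R)-5-{(1Z,3S,5E)-2-{[(tert-butyldimethylsilyl)oxy]methyl}-3-hydroxy-6-methyl-8-[(triethylsilyl)oxy]octa-1,5-dien-1-yl}-3-[(phenylsulfonyl)methyl]furan-2(5H)-one
Product: 19 (R)-5-{(1Z,3S,5E)-3-acetoxy-2-{[(tert-butyldimethylsilyl)oxy]methyl}-6-methyl-8-[(triethylsilyl)oxy]octa-1,5-dien-1-yl}-3-[(phenylsulfonyl)methyl]furan-2(5H)-one
Conditions: Ac2O, pyridine, DMAP (cat.), CH2Cl2, 0 °C
Reagents that add atoms: acetic anhydride, CC(=O)OC(C)=O
Why: DMAP-catalysed acetylation of the allylic alcohol proceeds with retention at C3.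

Step 11
Reactants: 19 (R)-5-{(1Z,3S,5E)-3-acetoxy-2-{[(tert-butyldimethylsilyl)oxy]methyl}-6-methyl-8-[(triethylsilyl)oxy]octa-1,5-dien-1-yl}-3-[(phenylsulfonyl)methyl]furan-2(5H)-one
Product: 21 (3E,6S,7Z)-6-acetoxy-7-{[(tert-butyldimethylsilyl)oxy]methyl}-3-methyl-8-{(R)-5-oxo-4-[(phenylsulfonyl)methyl]-2,5-dihydrofuran-2-yl}octa-3,7-dienal, via alkoxysulfonium chloride 20 (not isolated)
Conditions: (COCl)2, DMSO, CH2Cl2, −78 to −40 °C; then Et3N, −78 to −20 °C (used crude)
Reagents that add atoms: none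
Why: Swern-type oxidative desilylation: chlorodimethylsulfonium chloride cleaves the primary TES ether (the TBS ether survives) to an alkoxysulfonium salt that Et3N collapses to the aldehyde at low temperature, so the β,γ-alkene and the butenolide are not isomerised.

Step 12
Reactants: 21 (3E,6S,7Z)-6-acetoxy-7-{[(tert-butyldimethylsilyl)oxy]methyl}-3-methyl-8-{(R)-5-oxo-4-[(phenylsulfonyl)methyl]-2,5-dihydrofuran-2-yl}octa-3,7-dienal
Product: 22 (1(10)E,3S,4Z,6R,7R,8R)-3-acetoxy-15-[(tert-butyldimethylsilyl)oxy]-8-hydroxygermacra-1(10),4,11(13)-trien-12,6-olide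
Conditions: SmI2 (3 equiv), THF, 0 °C, syringe-pump addition of 21 to a final 2 mM; aqueous NH4Cl quench at −20 °C
Reagents that add atoms: none
Why: Proposed new method: SmI2 reduces the aldehyde to a samarium ketyl (C8 with reversed polarity) that adds to the electrophilic β-carbon C7 of the butenolide to close the ten-membered ring, and the resulting α-lactone radical (or, after a second electron transfer, the trivalent-samarium enolate) expels benzenesulfinate to unveil the exocyclic methylene; attack on the butenolide face opposite the C6–C5 bond gives the trans ring fusion of the strain-free heliangolide conformer (7R), and a staggered transition state with the O–Sm group anti to the incipient C11 centre and H8 over the lactone gives 8R; the closest known chemistry is SmI2 ketyl–olefin coupling onto butenolides and unsaturated esters together with radical allylation by 2-(sulfonylmethyl)acrylates.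

Step 13
Reactants: 22 (1(10)E,3S,4Z,6R,7R,8R)-3-acetoxy-15-[(tert-butyldimethylsilyl)oxy]-8-hydroxygermacra-1(10),4,11(13)-trien-12,6-olide
Product: 23 (1(10)E,3S,4Z,6R,7R,8R)-3-acetoxy-15-[(tert-butyldimethylsilyl)oxy]-8-(methacryloyloxy)germacra-1(10),4,11(13)-trien-12,6-olide
Conditions: methacrylic anhydride, Et3N, DMAP (cat.), CH2Cl2, 0 °C to rt
Reagents that add atoms: methacrylic anhydride, C=C(C)C(=O)OC(=O)C(C)=C
Why: DMAP-catalysed acyl transfer esterifies the secondary C8 alcohol with retention, the exocyclic enoate being left alone at this temperature.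

Step 14
Reactants: 23 (1(10)E,3S,4Z,6R,7R,8R)-3-acetoxy-15-[(tert-butyldimethylsilyl)oxy]-8-(methacryloyloxy)germacra-1(10),4,11(13)-trien-12,6-olide
Product: 24 (1R,3S,4Z,6R,7R,8R,10R)-3-acetoxy-15-[(tert-butyldimethylsilyl)oxy]-1,10-epoxy-8-(methacryloyloxy)germacra-4,11(13)-dien-12,6-olide
Conditions: dimethyldioxirane, acetone/CH2Cl2, −20 °C
Reagents that add atoms: dimethyldioxirane, CC1(C)OO1
Why: Dioxirane epoxidation attacks only the electron-rich 1(10)-alkene (the other three alkenes are electron-poor or flanked by two oxygenated carbons) and, because the E-alkene in the ten-membered ring exposes only its peripheral face, gives the trans-epoxide with 1R,10R configuration; the neutral conditions protect the epoxide.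

Step 15
Reactants: 24 (1R,3S,4Z,6R,7R,8R,10R)-3-acetoxy-15-[(tert-butyldimethylsilyl)oxy]-1,10-epoxy-8-(methacryloyloxy)germacra-4,11(13)-dien-12,6-olide
Product: 25 (1R,3S,4Z,6R,7R,8R,10R)-3-acetoxy-1,10-epoxy-15-hydroxy-8-(methacryloyloxy)germacra-4,11(13)-dien-12,6-olide (CNP0319155.1)
Conditions: HF·pyridine, pyridine, THF, 0 °C
Reagents that add atoms: none
Why: Buffered fluoride desilylation cleaves the primary allylic TBS ether without opening the epoxide or moving the C3 acetate, giving the target.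

**Compound list**

1 | 2-(bromomethyl)prop-2-enoic acid | C=C(CBr)C(=O)O | starting material
2 | sodium benzenesulfinate | [Na+].[O-]S(=O)c1ccccc1 | starting material
3 | 2-[(phenylsulfonyl)methyl]prop-2-enoic acid | C=C(CS(=O)(=O)c1ccccc1)C(=O)O | intermediate
4 | but-3-yn-1-ol | C#CCCO | starting material
5 | (but-3-yn-1-yloxy)triethylsilane | C#CCCO[Si](CC)(CC)CC | intermediate
6 | dimethyl{(E)-2-methyl-4-[(triethylsilyl)oxy]but-1-en-1-yl}alane | CC[Si](CC)(CC)OCC/C(C)=C/[Al](C)C | intermediate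
7 | lithium butyldimethyl{(E)-2-methyl-4-[(triethylsilyl)oxy]but-1-en-1-yl}aluminate | [Li+].CCCC[Al-](C)(C)/C=C(\C)CCO[Si](CC)(CC)CC | intermediate
8 | (E)-4-methyl-6-[(triethylsilyl)oxy]hex-3-en-1-ol | CC[Si](CC)(CC)OCC/C(C)=C/CCO | intermediate
9 | (E)-4-methyl-6-[(triethylsilyl)oxy]hex-3-enal | CC[Si](CC)(CC)OCC/C(C)=C/CC=O | intermediate
10 | (E)-cinnamaldehyde | O=C/C=C/c1ccccc1 | starting material
11 | tert-butyldimethyl(prop-2-yn-1-yloxy)silane | C#CCO[Si](C)(C)C(C)(C)C | starting material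
12 | methyl{3-[(tert-butyldimethylsilyl)oxy]prop-1-yn-1-yl}zinc | C[Zn]C#CCO[Si](C)(C)C(C)(C)C | intermediate
13 | (1E,3S)-6-[(tert-butyldimethylsilyl)oxy]-1-phenylhex-1-en-4-yn-3-ol | CC(C)(C)[Si](C)(C)OCC#C[C@@H](O)/C=C/c1ccccc1 | intermediate
14 | sodium (S)-2,2-bis(2-methoxyethoxy)-3-{[(tert-butyldimethylsilyl)oxy]methyl}-5-[(E)-styryl]-2,5-dihydro-1,2-oxaluminol-2-uide | [Na+].COCCO[Al-]1(OCCOC)O[C@@H](/C=C/c2ccccc2)C=C1CO[Si](C)(C)C(C)(C)C | intermediate
15 | (1E,3S,4Z)-6-[(tert-butyldimethylsilyl)oxy]-5-iodo-1-phenylhexa-1,4-dien-3-ol | CC(C)(C)[Si](C)(C)OC/C(I)=C/[C@@H](O)/C=C/c1ccccc1 | intermediate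
16 | (1E,3S,4Z)-6-[(tert-butyldimethylsilyl)oxy]-5-iodo-1-phenylhexa-1,4-dien-3-yl 2-[(phenylsulfonyl)methyl]prop-2-enoate | CC(C)(C)[Si](C)(C)OC/C(I)=C/[C@@H](OC(=O)C(=C)CS(=O)(=O)c1ccccc1)/C=C/c1ccccc1 | intermediate
17 | (S)-5-{(Z)-3-[(tert-butyldimethylsilyl)oxy]-2-iodoprop-1-en-1-yl}-3-[(phenylsulfonyl)methyl]furan-2(5H)-one | CC(C)(C)[Si](C)(C)OC/C(I)=C/[C@H]1OC(=O)C(CS(=O)(=O)c2ccccc2)=C1 | intermediate
18 | (R)-5-{(1Z,3S,5E)-2-{[(tert-butyldimethylsilyl)oxy]methyl}-3-hydroxy-6-methyl-8-[(triethylsilyl)oxy]octa-1,5-dien-1-yl}-3-[(phenylsulfonyl)methyl]furan-2(5H)-one | CC[Si](CC)(CC)OCC/C(C)=C/C[C@H](O)/C(CO[Si](C)(C)C(C)(C)C)=C\[C@H]1OC(=O)C(CS(=O)(=O)c2ccccc2)=C1 | intermediate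
19 | (R)-5-{(1Z,3S,5E)-3-acetoxy-2-{[(tert-butyldimethylsilyl)oxy]methyl}-6-methyl-8-[(triethylsilyl)oxy]octa-1,5-dien-1-yl}-3-[(phenylsulfonyl)methyl]furan-2(5H)-one | CC[Si](CC)(CC)OCC/C(C)=C/C[C@H](OC(C)=O)/C(CO[Si](C)(C)C(C)(C)C)=C\[C@H]1OC(=O)C(CS(=O)(=O)c2ccccc2)=C1 | intermediate
20 | dimethyl(alkoxy)sulfonium chloride of the primary C8 oxygen of 19 | [Cl-].C[S+](C)OCC/C(C)=C/C[C@H](OC(C)=O)/C(CO[Si](C)(C)C(C)(C)C)=C\[C@H]1OC(=O)C(CS(=O)(=O)c2ccccc2)=C1 | intermediate
21 | (3E,6S,7Z)-6-acetoxy-7-{[(tert-butyldimethylsilyl)oxy]methyl}-3-methyl-8-{(R)-5-oxo-4-[(phenylsulfonyl)methyl]-2,5-dihydrofuran-2-yl}octa-3,7-dienal | O=CC/C(C)=C/C[C@H](OC(C)=O)/C(CO[Si](C)(C)C(C)(C)C)=C\[C@H]1OC(=O)C(CS(=O)(=O)c2ccccc2)=C1 | intermediate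
22 | (1(10)E,3S,4Z,6R,7R,8R)-3-acetoxy-15-[(tert-butyldimethylsilyl)oxy]-8-hydroxygermacra-1(10),4,11(13)-trien-12,6-olide | O[C@@H]1C/C(C)=C/C[C@H](OC(C)=O)/C(CO[Si](C)(C)C(C)(C)C)=C\[C@H]2OC(=O)C(=C)[C@@H]21 | intermediate
23 | (1(10)E,3S,4Z,6R,7R,8R)-3-acetoxy-15-[(tert-butyldimethylsilyl)oxy]-8-(methacryloyloxy)germacra-1(10),4,11(13)-trien-12,6-olide | C=C(C)C(=O)O[C@@H]1C/C(C)=C/C[C@H](OC(C)=O)/C(CO[Si](C)(C)C(C)(C)C)=C\[C@H]2OC(=O)C(=C)[C@@H]21 | intermediate
24 | (1R,3S,4Z,6R,7R,8R,10R)-3-acetoxy-15-[(tert-butyldimethylsilyl)oxy]-1,10-epoxy-8-(methacryloyloxy)germacra-4,11(13)-dien-12,6-olide | C=C(C)C(=O)O[C@@H]1C[C@@]2(C)O[C@@H]2C[C@H](OC(C)=O)/C(CO[Si](C)(C)C(C)(C)C)=C\[C@H]2OC(=O)C(=C)[C@@H]21 | intermediate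
25 | (1R,3S,4Z,6R,7R,8R,10R)-3-acetoxy-1,10-epoxy-15-hydroxy-8-(methacryloyloxy)germacra-4,11(13)-dien-12,6-olide (CNP0319155.1) | C=C(C)C(=O)O[C@@H]1C[C@@]2(C)O[C@@H]2C[C@H](OC(C)=O)/C(CO)=C\[C@H]2OC(=O)C(=C)[C@@H]21 | target

**Step count**

Total: 15 steps. Longest linear sequence: 11 steps (steps 5–15, from 10 and 11). Steps 1 and 2–4 are side branches.

**Steps most likely to fail, with fallbacks**

Step 12 (ketyl macrocyclisation). Ten-membered ring closure by a ketyl has no direct precedent; pinacol dimers, simple aldehyde reduction or the C8 epimer are the likely failures. The fallback sets out from aldehyde 21 and comes back to the route at methacrylate 23. The ring is closed through a closed-shell allylmetal instead of a radical: Pd(PPh3)4 (5 mol %) and Et2Zn in THF at high dilution ionise the allyl sulfone to a π-allylpalladium complex, zinc turns it into a nucleophilic allylzinc, and this adds to the C8 aldehyde through a chair transition state. That mode is expected to give the anti adduct, the 8-epimeric alcohol F1. Mitsunobu esterification of F1 with methacrylic acid (PPh3, DIAD, toluene, 0 °C) inverts C8 and installs the ester in one operation, giving 23.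

Step 9 (ligand-controlled Ni/Cr coupling). The sulfonamide ligands are well tested on 2-haloallyl and E-iodoalkene partners, but not on a Z-trisubstituted iodoalkene, so the C3 selectivity may be low. The fallback sets out from iodide 17 and aldehyde 9 and comes back at alcohol 18. The coupling is run without the chiral ligand (CrCl2, NiCl2 cat., DMSO/THF) to give the C3-epimeric alcohol mixture F2. This is oxidised with Dess–Martin periodinane to the enone F3. Reduction with (R)-2-methyl-CBS-oxazaborolidine and catecholborane at −78 °C (alkenyl as the large group) then sets 3S under reagent control and gives 18.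

Step 14 (face selectivity of the epoxidation). The outcome rests on the ring conformation and could give the wrong trans-epoxide. The fallback sets out from acetate 19 and comes back at epoxide 24, with the epoxide made before the ring under reagent control.
- Shi epoxidation of 19 (D-fructose-derived Shi ketone, Oxone (2KHSO5·KHSO4·K2SO4), K2CO3, MeCN/dimethoxymethane/aqueous buffer, 0 °C) gives the (R,R)-epoxy bis-silyl ether F4; only the electron-rich 1(10)-alkene reacts.
- Oxidative desilylation as in step 11 (with iPr2NEt, kept at −78 °C) passes through the alkoxysulfonium chloride F5 to the epoxy aldehyde F6.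
- SmI2 cyclisation as in step 12 gives the epoxy macrocyclic alcohol F7; the epoxide is not adjacent to the ketyl carbon and is not opened.
- Methacryloylation as in step 13 gives 24.

**Further compounds**

F1 | step 12 | (1(10)E,3S,4Z,6R,7R,8S)-3-acetoxy-15-[(tert-butyldimethylsilyl)oxy]-8-hydroxygermacra-1(10),4,11(13)-trien-12,6-olide (8-epimer of 22) | O[C@H]1C/C(C)=C/C[C@H](OC(C)=O)/C(CO[Si](C)(C)C(C)(C)C)=C\[C@H]2OC(=O)C(=C)[C@@H]21
F2 | step 9 | (R)-5-{(1Z,5E)-2-{[(tert-butyldimethylsilyl)oxy]methyl}-3-hydroxy-6-methyl-8-[(triethylsilyl)oxy]octa-1,5-dien-1-yl}-3-[(phenylsulfonyl)methyl]furan-2(5H)-one, mixture of carbinol epimers | CC[Si](CC)(CC)OCC/C(C)=C/CC(O)/C(CO[Si](C)(C)C(C)(C)C)=C\[C@H]1OC(=O)C(CS(=O)(=O)c2ccccc2)=C1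
F3 | step 9 | (R)-5-{(1Z,5E)-2-{[(tert-butyldimethylsilyl)oxy]methyl}-6-methyl-3-oxo-8-[(triethylsilyl)oxy]octa-1,5-dien-1-yl}-3-[(phenylsulfonyl)methyl]furan-2(5H)-one | CC[Si](CC)(CC)OCC/C(C)=C/CC(=O)/C(CO[Si](C)(C)C(C)(C)C)=C\[C@H]1OC(=O)C(CS(=O)(=O)c2ccccc2)=C1
F4 | step 14 | (R)-5-{(1Z,3S)-3-acetoxy-2-{[(tert-butyldimethylsilyl)oxy]methyl}-4-{(2R,3R)-3-methyl-3-{2-[(triethylsilyl)oxy]ethyl}oxiran-2-yl}but-1-en-1-yl}-3-[(phenylsulfonyl)methyl]furan-2(5H)-one | CC[Si](CC)(CC)OCC[C@@]1(C)O[C@@H]1C[C@H](OC(C)=O)/C(CO[Si](C)(C)C(C)(C)C)=C\[C@H]1OC(=O)C(CS(=O)(=O)c2ccccc2)=C1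
F5 | step 14 | dimethyl(alkoxy)sulfonium chloride of the primary oxygen of F4 | [Cl-].C[S+](C)OCC[C@@]1(C)O[C@@H]1C[C@H](OC(C)=O)/C(CO[Si](C)(C)C(C)(C)C)=C\[C@H]1OC(=O)C(CS(=O)(=O)c2ccccc2)=C1
F6 | step 14 | 2-{(2R,3R)-3-{(2S,3Z)-2-acetoxy-3-{[(tert-butyldimethylsilyl)oxy]methyl}-4-{(R)-5-oxo-4-[(phenylsulfonyl)methyl]-2,5-dihydrofuran-2-yl}but-3-en-1-yl}-2-methyloxiran-2-yl}acetaldehyde | O=CC[C@@]1(C)O[C@@H]1C[C@H](OC(C)=O)/C(CO[Si](C)(C)C(C)(C)C)=C\[C@H]1OC(=O)C(CS(=O)(=O)c2ccccc2)=C1
F7 | step 14 | (1R,3S,4Z,6R,7R,8R,10R)-3-acetoxy-15-[(tert-butyldimethylsilyl)oxy]-1,10-epoxy-8-hydroxygermacra-4,11(13)-dien-12,6-olide | O[C@@H]1C[C@@]2(C)O[C@@H]2C[C@H](OC(C)=O)/C(CO[Si](C)(C)C(C)(C)C)=C\[C@H]2OC(=O)C(=C)[C@@H]21
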